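**Assumptions**
- The target has no stereocentres (C-2 of the chromene carries two methyls), so "single enantiomer" is moot. The only stereochemistry in the route is a racemic trans-epoxide that is destroyed in Step 9.
- Chromene annulation of resacetophenone is assumed to favour the linear 6-acetyl-7-hydroxy isomer, with the angular isomer removed by chromatography.
- The diketone is drawn in its keto form, although it exists largely as the chelated enol.

## Retrosynthesis
1. Remove both MOM groups from the protected dibenzoylmethane (15). This ends the synthesis.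
2. **Key disconnection (not Baker–Venkataraman or ester Claisen condensation):** the 1,3-diketone comes from Pd(0)-catalysed isomerisation of an α,β-epoxy ketone. That epoxide comes from Weitz–Scheffer epoxidation of a chalcone, which comes from Claisen–Schmidt condensation of ketone **5** with aldehyde **11**.
3. Ketone **5**: the only new ring, the 2,2-dimethylpyran, is built first by phenol/prenal annulation of resacetophenone (1), followed by MOM protection.
4. Aldehyde **11**: the prenyl group is installed by O-allylation, Claisen rearrangement, MOM protection and cross-metathesis with 2-methyl-2-butene.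
5. Ring order: the pyran ring forms in Step 1. A transient oxirane forms in Step 9 and is opened immediately. No other rings are made.

## Route

**Step 1**
Reactants: 1 (2,4-dihydroxyacetophenone) and 2 (3-methylbut-2-enal).
Product: 3, 1-(7-hydroxy-2,2-dimethyl-2H-chromen-6-yl)ethanone.
Conditions: pyridine, reflux, 24 h.
Reagents that add atoms: 2, 3-methylbut-2-enal, CC(C)=CC=O.
Why: Phenol–enal annulation (Knoevenagel-type o-quinone methide formation, then 6π-oxa-electrocyclisation) occurs at the less hindered C-5 next to the 4-OH. The 2-OH stays chelated to the ketone.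

**Step 2**
Reactants: 3 and 4 (chloromethyl methyl ether).
Product: 5, 1-(7-(methoxymethoxy)-2,2-dimethyl-2H-chromen-6-yl)ethanone.
Conditions: NaH, THF, 0 °C; then 4, 0 °C to rt.
Reagents that add atoms: 4, MOMCl, COCCl.
Why: Deprotonating the chelated phenol and alkylating it gives the MOM ether (Williamson-type acetal formation). The MOM group prevents flavonol/aurone formation under the basic H2O2 conditions of Step 9.

**Step 3**
Reactants: 6 (4-hydroxybenzaldehyde) and 7 (allyl bromide).
Product: 8, 4-(allyloxy)benzaldehyde.
Conditions: K2CO3, acetone, reflux.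
Reagents that add atoms: 7, allyl bromide, C=CCBr.
Why: Williamson O-alkylation of the phenoxide.

**Step 4**
Reactant: 8.
Product: 9, 3-allyl-4-hydroxybenzaldehyde.
Conditions: neat or NMP, 200 °C (microwave), 1 h.
Reagents that add atoms: none.
Why: Aromatic Claisen [3,3] rearrangement. It goes ortho because the para position is blocked.

**Step 5**
Reactants: 9 and 4.
Product: 10, 3-allyl-4-(methoxymethoxy)benzaldehyde.
Conditions: MOMCl, i-Pr2NEt, CH2Cl2, 0 °C to rt.
Reagents that add atoms: 4, MOMCl, COCCl.
Why: Acetal protection of the phenol. This prevents the free phenol from poisoning the Ru catalyst in Step 6 and from deactivating the aldehyde in Step 7.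

**Step 6**
Reactants: 10 and 11 (2-methylbut-2-ene).
Product: 12, 4-(methoxymethoxy)-3-(3-methylbut-2-en-1-yl)benzaldehyde.
Conditions: Grubbs II (5 mol%), 1,4-benzoquinone (10 mol%), 2-methylbut-2-ene (20 equiv), CH2Cl2, 40 °C.
Reagents that add atoms: 11, 2-methylbut-2-ene, CC=C(C)C (supplies the =CMe2 terminus; propene is lost).
Why: Cross-metathesis of the terminal allyl alkene with a trisubstituted partner gives the prenyl group. Benzoquinone suppresses Ru–H-mediated isomerisation to the propenyl arene.

**Step 7**
Reactants: 5 and 12.
Product: 13, (E)-chalcone, 1-(7-MOMO-2,2-dimethylchromen-6-yl)-3-(4-MOMO-3-prenylphenyl)prop-2-en-1-one.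
Conditions: NaOH (aq), EtOH/THF, rt, 16 h.
Reagents that add atoms: none (loses H2O).
Why: Claisen–Schmidt aldol condensation. Dehydration gives the thermodynamic E-enone.

**Step 8**
Reactants: 13 and 14 (hydrogen peroxide).
Product: 15, racemic trans-α,β-epoxy ketone.
Conditions: 30% H2O2, 2 M NaOH, THF/MeOH, 0 °C to rt.
Reagents that add atoms: 14, H2O2, OO.
Why: Weitz–Scheffer nucleophilic epoxidation is selective for the electron-poor enone. The chromene and prenyl alkenes are inert. The two new stereocentres are racemic and trans, and are erased in Step 9.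

**Step 9**
Reactant: 15.
Product: 16, 1-(7-MOMO-2,2-dimethylchromen-6-yl)-3-(4-MOMO-3-prenylphenyl)propane-1,3-dione.
Conditions: Pd(PPh3)4 (5 mol%), benzene, 80 °C, 6 h.
Reagents that add atoms: none (isomerisation).
Why: Pd(0) inserts into the Cα–O bond of the epoxy ketone. β-Hydride elimination from the resulting alkoxide carbon gives the second C=O, and C–H reductive elimination gives the CH2 (Pd-catalysed epoxy-ketone to 1,3-diketone isomerisation). The carbon skeleton is set here with no stereochemical issue, because both former epoxide carbons become sp2 or CH2.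

**Step 10**
Reactant: 16.
Product: 17, Glyinflanin C.
Conditions: 3 M HCl, THF/MeOH (1:1), 40 °C, 4 h.
Reagents that add atoms: none (the MOM groups leave as CH2(OMe)2/CH2O).
Why: Acid-catalysed acetal hydrolysis releases both phenols. The electron-poor aryl rings disfavour protonation of the prenyl and chromene alkenes under these mild conditions.

## Compound list
1 | 2,4-dihydroxyacetophenone | CC(=O)c1ccc(O)cc1O | starting material
2 | 3-methylbut-2-enal | CC(C)=CC=O | starting material
3 | 1-(7-hydroxy-2,2-dimethyl-2H-chromen-6-yl)ethanone | CC(=O)c1cc2C=CC(C)(C)Oc2cc1O | intermediate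
4 | chloromethyl methyl ether | COCCl | reagent
5 | 1-(7-MOMO-2,2-dimethyl-2H-chromen-6-yl)ethanone | CC(=O)c1cc2C=CC(C)(C)Oc2cc1OCOC | intermediate
6 | 4-hydroxybenzaldehyde | O=Cc1ccc(O)cc1 | starting material
7 | allyl bromide | C=CCBr | reagent
8 | 4-(allyloxy)benzaldehyde | C=CCOc1ccc(C=O)cc1 | intermediate
9 | 3-allyl-4-hydroxybenzaldehyde | C=CCc1cc(C=O)ccc1O | intermediate
10 | 3-allyl-4-(methoxymethoxy)benzaldehyde | C=CCc1cc(C=O)ccc1OCOC | intermediate
11 | 2-methylbut-2-ene | CC=C(C)C | reagent
12 | 4-(methoxymethoxy)-3-prenylbenzaldehyde | CC(C)=CCc1cc(C=O)ccc1OCOC | intermediate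
13 | (E)-chalcone | CC(C)=CCc1cc(/C=C/C(=O)c2cc3C=CC(C)(C)Oc3cc2OCOC)ccc1OCOC | intermediate
14 | hydrogen peroxide | OO | reagent
15 | trans-epoxy ketone (racemic, relative configuration shown) | O=C(c1cc2C=CC(C)(C)Oc2cc1OCOC)[C@H]1O[C@@H]1c1ccc(OCOC)c(CC=C(C)C)c1 | intermediate
16 | bis-MOM 1,3-diketone | CC(C)=CCc1cc(C(=O)CC(=O)c2cc3C=CC(C)(C)Oc3cc2OCOC)ccc1OCOC | intermediate
17 | Glyinflanin C | CC(C)=CCc1cc(C(=O)CC(=O)c2cc3c(cc2O)OC(C)(C)C=C3)ccc1O | target

## Totals
- Total steps: 10.
- Longest linear sequence: 8 steps (6 → 8 → 9 → 10 → 12 → 13 → 15 → 16 → 17).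

## Three steps most likely to fail
1. **Step 9 (Pd isomerisation of the chalcone epoxide).** Diaryl-type epoxy ketones can undergo competing deoxygenation back to the chalcone or Meinwald aryl/acyl migration.
   - Fallback: abandon the epoxide. Oxidise aldehyde 12 to the methyl ester (NaClO2, then TMSCHN2) and perform a crossed Claisen condensation with ketone 5 using LiHMDS to give 16.
2. **Step 1 (regioselective chromene annulation).** Formation of the angular 8-acetyl isomer lowers the yield.
   - Fallback: selectively O-alkylate the 4-OH with 3-chloro-3-methylbut-1-yne (K2CO3, KI), then cyclise thermally by propargyl Claisen/1,5-H shift in PhNEt2, and separate isomers.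
3. **Step 6 (cross-metathesis to the prenyl group).** Allyl-to-propenyl isomerisation or low conversion can give poor yields.
   - Fallback: make 3-bromo-4-MOMO-benzaldehyde from commercial 3-bromo-4-hydroxybenzaldehyde and protect the aldehyde as its acetal. Then do Mg/Br exchange and CuI-catalysed SN2 coupling with prenyl bromide, followed by acetal hydrolysis.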